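(All runs were generated by integration for an exercise; the scatter is artificial.)

Watch [D] while Z goes, for from it I reckon how much of Z ends as L.

| flask | Z | D | G | temperature | remark | time |
|---|---|---|---|---|---|---|
| birch | 0.21 M | 0.231 M | 0.063 M | 25 °C | run made earlier |  |
| maple | 0.21 M | 0.231 M | 0.032 M | 25 °C | run made earlier |  |
| zeta | 0.21 M | 0.231 M | 0.0630 M |  | everything together at the start at 5 °C, warmed to 25 °C at 3.0 min | 4.0 min |
| gamma | 0.21 M | 0.231 M (fed, over 3.0 min) | 0.0630 M |  | the addition at 5 °C, then warmed to 25 °C; the feed brings no volume worth counting | 4.0 min |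
| theta | 0.21 M (in portions, 4, over 3.0 min) | 0.231 M | 0.0630 M | 25 °C | first portion at the start, last at 3.0 min | 4.0 min |
| beta | 0.21 M (fed, over 3.0 min) | 0.231 M | 0.0630 M | 25 °C | all else is in the flask from the start; the feed brings no volume worth counting | 4.0 min |
| epsilon | 0.21 M | 0.231 M | 0.0630 M | 25 °C | everything together at the start | 4.0 min |

birch run (percent of the Z charged)

| time / min | L / % | Z / % |
|---|---|---|
| 0.333 | 42.0 | 18.6 |
| 1.00 | 48.0 | 2.1 |
| 2.00 | 48.2 | 0.8 |
| 3.00 | 48.0 | 0.1 |
| 4.00 | 48.6 | 0 |

maple run (percent of the Z charged)

| time / s | L / % | Z / % |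
|---|---|---|
| 10.0 | 35.1 | 39.1 |
| 12.0 | 36.5 | 34.4 |
| 20.0 | 42.9 | 19.2 |
| 30.0 | 46.0 | 10.9 |
| 50.0 | 47.7 | 3.8 |

(readings scatter by 0.5 percentage points)

- L is meant together with its Q
- solid, in amounts per volume of the solution: Q
- the earlier runs were read with a standard deviation of 0.5 percentage points
- on the list of suspects stand: Z + D -> L; Z + D -> X; Q <-> L; Z + G -> J
- the earlier runs do not show what temperature does; that part of a forecast is a guess

1. which flask leads in amount of L, in percent of the Z charged ("all alike" within 1.5 percentage points) (zeta / gamma / theta / beta / epsilon / all alike)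
2. how much L is there at the end, in percent of the Z charged: zeta
3. how much L is there at the end, in percent of the Z charged: gamma
4. how much L is there at the end, in percent of the Z charged: theta
5. how much L is there at the end, in percent of the Z charged: beta
6. how much L is there at the end, in percent of the Z charged: epsilon

In the maple run at 10.0 s, Z reads 39.1 % and L 35.1 %, so L has taken 57.6 % of the Z used. I count one D for each Z used, which is rough for J, so [D] averages 0.167 M over that stretch. If L's share is [D]/([D] + crossover), the reading gives 0.123 M. This is the crossover [D], the [D] at which L and the other paths take equal shares of Z.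

Summing that share as [D] falls, L equals the D used, less the crossover times the logarithm of ([D] at start + crossover) over ([D] at end + crossover). With Z used up, that count takes [D] from 0.231 M to 0.0210 M, the logarithm is 0.900, and L comes to 47.4 %. The birch run, a different run from the one that gave the crossover, reads 48.0 % at 3.00 min. The sum holds no [Z], so in my reckoning feeding Z leaves it as it is, and I commit to 47.4 % for epsilon, theta and beta. Gamma, with D fed in, does not start from that [D], and I give it no number.

The weak link is the cold, since the crossover is read at 25 °C and the runs do not show it at 5 °C. So I recast zeta as a span. A crossover of 0.246 M gives 32.1 %, and one of 0.0614 M gives 63.0 %.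

The forecast names epsilon as leader at 48.5 %, with zeta 48 %, gamma 25 %, theta 46 % and beta 43 %: “Zeta finishes during the cold stage, also about 48, though the temperature effect is a guess”. Its zeta lies inside my span, where I name no point, and its theta and beta stand below my 47.4 %.

The flasks give zeta 62.4 %, gamma 30.7 %, theta 47.9 %, beta 48.0 % and epsilon 48.0 %, so zeta leads.

    Z + D → L (k = 0.330 M⁻¹ s⁻¹, Ea = 46.0 kJ mol⁻¹)
    Z + D → X, rate k2*[Z] as long as [D] is above zero (k = 0.0360 s⁻¹, Ea = 72.0 kJ mol⁻¹)
    Q ⇌ L, rate k3*(cs3 - [L]) while solid is left; crystals form when [L] > cs3 (solubility = 0.0870 M, k = 0.920 s⁻¹)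
    Z + G → J (k = 0.150 M⁻¹ s⁻¹, Ea = 63.0 kJ mol⁻¹)
    (constants at 25 °C)

Forecast and flask part at zeta. In zeta L starts at 4.5 times the rate of X, which puts the crossover of L against X alone, at the cold start, at 0.0513 M; in the equations J uses no D. Held through the warming, and with [D] ending at 16.8 % of its charge, the same sum gives 63.6 % against the 62.4 % in the flask. The neighbour of zeta charged with 0.39 M of D ends with [D] at 48.7 % of its charge, and the sum gives 80.6 %, where that flask holds 80.4 %.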